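**Retrosynthetic overview**
1. The C3 acetate is installed last; the ten-membered ring is closed at C5–C6 by nickel-mediated reductive coupling of a primary alkyl bromide (alkyl radical) with the (Z)-alkenyl bromide.
2. The alkyl bromide comes from hydroboration of a 4-vinylbutenolide; the butenolide comes from alkoxide-directed anti-carbomagnesiation of a propargylic alcohol with vinylmagnesium bromide, then CO2.
3. C11a is set by zinc–ProPhenol alkynylation of an enal; C9 is set by CBS reduction of the enone.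
4. The (E)-C10=C11 alkene and both carbonyls come from oxidative opening of a 2-alkyl-3-methylfuran; the (Z)-alkenyl bromide comes from but-2-yn-1-ol.
5. Ring order: furan (sacrificial) → butenolide (step 8) → ten-membered carbocycle (step 12).

Assumption: (S,S)-ProPhenol is taken as the ligand enantiomer that delivers the alkynyl group to the Si face of the aldehyde; if the sense is the reverse, (R,R)-ProPhenol is used and nothing else changes.

Locants for the macrocycles follow cyclodeca[b]furan numbering (O1, C2=O, C3, C3a, C4 … C11, C11a).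

**Step 1**
Reactants: 1 but-2-yn-1-ol
Product: 3 (Z)-3-bromobut-2-en-1-ol, via cyclic alkenylalanate 2 (not isolated)
Conditions: NaAlH2(OCH2CH2OCH3)2 (Red-Al, 1.1 equiv), Et2O, 0 °C; then NBS, −78 → 0 °C
Reagents that add atoms: N-bromosuccinimide, O=C1CCC(=O)N1Br
Why: alkoxide-directed trans-hydroalumination of the propargylic alcohol places aluminium on C3 cis to the CH2O group in a five-membered alanate, and bromodealumination with retention gives the Z-alkenyl bromide (hydroalumination–halogenation).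

**Step 2**
Reactants: 3 (Z)-3-bromobut-2-en-1-ol
Product: 4 (Z)-1,3-dibromobut-2-ene
Conditions: PBr3 (0.4 equiv), Et2O, 0 °C
Reagents that add atoms: phosphorus tribromide, BrP(Br)Br
Why: SN2 conversion of the primary allylic alcohol into the bromide, which leaves the alkenyl bromide and its Z geometry untouched.

**Step 3**
Reactants: 5 3-methylfuran
Product: 6 2-bromo-3-methylfuran
Conditions: NBS, DMF, 0 °C → rt, dark
Reagents that add atoms: N-bromosuccinimide, O=C1CCC(=O)N1Br
Why: electrophilic aromatic bromination at the α-position next to the methyl group, the most nucleophilic site of the furan.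

**Step 4**
Reactants: 6 2-bromo-3-methylfuran; 4 (Z)-1,3-dibromobut-2-ene
Product: 8 2-[(2Z)-3-bromobut-2-en-1-yl]-3-methylfuran, via 2-lithio-3-methylfuran 7 (not isolated)
Conditions: n-BuLi, THF, −78 °C; then 4, −78 → 0 °C
Reagents that add atoms: none
Why: bromine–lithium exchange gives the 2-furyllithium regiospecifically, and it is alkylated by SN2 displacement of the allylic bromide, which is far more reactive than the alkenyl bromide and keeps the Z geometry.

**Step 5**
Reactants: 8 2-[(2Z)-3-bromobut-2-en-1-yl]-3-methylfuran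
Product: 10 (2E,6Z)-7-bromo-3-methyl-4-oxoocta-2,6-dienal, via (2Z,6Z)-isomer 9 (not isolated)
Conditions: NBS, NaHCO3, acetone/H2O (10:1), −20 °C; then pyridine, 0 °C → rt
Reagents that add atoms: water, O
Why: oxidative ring opening of the furan (2,5-addition of bromonium/water, then collapse) gives the cis-ene-dicarbonyl and pyridine isomerises it to the more stable E-4-oxo-enal, so furan C2 becomes the ketone, C5 the aldehyde and C3=C4 the E-trisubstituted alkene.

**Step 6**
Reactants: 10 (2E,6Z)-7-bromo-3-methyl-4-oxoocta-2,6-dienal; 11 tert-butyldimethyl(prop-2-yn-1-yloxy)silane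
Product: 13 (4R,5E,9Z)-10-bromo-1-[(tert-butyldimethylsilyl)oxy]-4-hydroxy-6-methylundeca-5,9-dien-2-yn-7-one, via alkynyl(methyl)zinc 12 (not isolated)
Conditions: Me2Zn (3 equiv), (S,S)-ProPhenol (10 mol %), Ph3PO (20 mol %), toluene, 0 °C
Reagents that add atoms: none
Why: dinuclear zinc–ProPhenol catalysed enantioselective alkynylation of an α,β-unsaturated aldehyde, in which the aldehyde reacts and the ketone does not, and delivery of the alkynyl group to the Si face sets C4 as R.

**Step 7**
Reactants: 13 (4R,5E,9Z)-10-bromo-1-[(tert-butyldimethylsilyl)oxy]-4-hydroxy-6-methylundeca-5,9-dien-2-yn-7-one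
Product: 14 (4R,5E,7S,9Z)-10-bromo-1-[(tert-butyldimethylsilyl)oxy]-6-methylundeca-5,9-dien-2-yne-4,7-diol
Conditions: (R)-Me-CBS oxazaborolidine (1 equiv), catecholborane (3 equiv), toluene/CH2Cl2, −78 °C; MeOH quench
Reagents that add atoms: none
Why: Corey–Bakshi–Shibata reduction in which the α-methylalkenyl group is the large and the CH2 group the small substituent, so the (R)-catalyst gives the 7S alcohol by reagent control and any minor C4 epimer from step 6 becomes a separable diastereomer.

**Step 8**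
Reactants: 14 (4R,5E,7S,9Z)-10-bromo-1-[(tert-butyldimethylsilyl)oxy]-6-methylundeca-5,9-dien-2-yne-4,7-diol; 15 vinylmagnesium bromide
Product: 18 (5R)-5-[(1E,3S,5Z)-6-bromo-3-hydroxy-2-methylhepta-1,5-dien-1-yl]-3-{[(tert-butyldimethylsilyl)oxy]methyl}-4-ethenylfuran-2(5H)-one, via alkenylmagnesium chelate 16 (not isolated), via Z-hydroxy acid 17 (not isolated)
Conditions: CH2=CHMgBr (6 equiv), THF, reflux; CO2 (1 atm), −20 °C → rt; 1 M HCl, rt
Reagents that add atoms: carbon dioxide, O=C=O
Why: the C4 magnesium alkoxide directs anti-carbomagnesiation of the alkyne (vinyl to the proximal carbon, magnesium to the distal carbon in a five-membered chelate cis to C4), CO2 carboxylates the C–Mg bond with retention and the Z-γ-hydroxy acid lactonises on acidification, while C4 is untouched and the alkenyl bromide is inert without a transition metal.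

**Step 9**
Reactants: 18 (5R)-5-[(1E,3S,5Z)-6-bromo-3-hydroxy-2-methylhepta-1,5-dien-1-yl]-3-{[(tert-butyldimethylsilyl)oxy]methyl}-4-ethenylfuran-2(5H)-one
Product: 19 (1E,3S,5Z)-6-bromo-1-[(2R)-4-{[(tert-butyldimethylsilyl)oxy]methyl}-3-ethenyl-5-oxo-2,5-dihydrofuran-2-yl]-2-methylhepta-1,5-dien-3-yl propanoate
Conditions: (EtCO)2O, pyridine, DMAP (cat.), CH2Cl2, 0 °C
Reagents that add atoms: propionic anhydride, CCC(=O)OC(=O)CC
Why: DMAP-catalysed acylation of the only free hydroxyl under conditions too weakly basic to epimerise the butenolide γ-position.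

**Step 10**
Reactants: 19 (1E,3S,5Z)-6-bromo-1-[(2R)-4-{[(tert-butyldimethylsilyl)oxy]methyl}-3-ethenyl-5-oxo-2,5-dihydrofuran-2-yl]-2-methylhepta-1,5-dien-3-yl propanoate
Product: 21 (1E,3S,5Z)-6-bromo-1-[(2R)-4-{[(tert-butyldimethylsilyl)oxy]methyl}-3-(2-hydroxyethyl)-5-oxo-2,5-dihydrofuran-2-yl]-2-methylhepta-1,5-dien-3-yl propanoate, via B-alkyl-9-BBN adduct 20 (not isolated)
Conditions: 9-BBN (1.3 equiv), THF, 0 °C → rt; then H2O2, pH 7 phosphate buffer, 0 °C → rt
Reagents that add atoms: hydrogen peroxide, OO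
Why: anti-Markovnikov hydroboration by 9-BBN of the only monosubstituted alkene, which ignores the trisubstituted alkenes, the esters and the lactone, followed by buffered oxidation to the primary alcohol.

**Step 11**
Reactants: 21 (1E,3S,5Z)-6-bromo-1-[(2R)-4-{[(tert-butyldimethylsilyl)oxy]methyl}-3-(2-hydroxyethyl)-5-oxo-2,5-dihydrofuran-2-yl]-2-methylhepta-1,5-dien-3-yl propanoate
Product: 22 (1E,3S,5Z)-6-bromo-1-[(2R)-3-(2-bromoethyl)-4-{[(tert-butyldimethylsilyl)oxy]methyl}-5-oxo-2,5-dihydrofuran-2-yl]-2-methylhepta-1,5-dien-3-yl propanoate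
Conditions: CBr4, PPh3, CH2Cl2, 0 °C
Reagents that add atoms: carbon tetrabromide, BrC(Br)(Br)Br
Why: Appel reaction converts the primary alcohol into the bromide under neutral conditions.

**Step 12**
Reactants: 22 (1E,3S,5Z)-6-bromo-1-[(2R)-3-(2-bromoethyl)-4-{[(tert-butyldimethylsilyl)oxy]methyl}-5-oxo-2,5-dihydrofuran-2-yl]-2-methylhepta-1,5-dien-3-yl propanoate
Product: 23 (6Z,9S,10E,11aR)-3-{[(tert-butyldimethylsilyl)oxy]methyl}-6,10-dimethyl-2-oxo-2,4,5,8,9,11a-hexahydrocyclodeca[b]furan-9-yl propanoate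
Conditions: NiBr2·DME (1.0 equiv), 4,4'-di-tert-butyl-2,2'-bipyridine (1.1 equiv), Mn powder (6 equiv), DMA/THF, 22 added by syringe pump over 12 h (final 0.002 M), 35 °C
Reagents that add atoms: none
Why: Proposed new method: intramolecular nickel-mediated reductive cross-electrophile coupling in which zerovalent nickel (from NiBr2 and Mn) inserts into the alkenyl C–Br bond with retention of the Z geometry, the reduced alkenylnickel abstracts bromine from the tethered primary bromide, and the primary alkyl radical recombines with that same nickel centre before reductive elimination forms C5–C6; because the radical is born next to the metal its capture should outrun 5-exo addition to the side-chain C1=C2 alkene, high dilution suppresses dimers, no stereocentre is involved, and the closest known reaction type is the intermolecular nickel-catalysed reductive coupling of alkenyl bromides with primary alkyl bromides.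

**Step 13**
Reactants: 23 (6Z,9S,10E,11aR)-3-{[(tert-butyldimethylsilyl)oxy]methyl}-6,10-dimethyl-2-oxo-2,4,5,8,9,11a-hexahydrocyclodeca[b]furan-9-yl propanoate
Product: 25 (6Z,9S,10E,11aR)-3-[(acetyloxy)methyl]-6,10-dimethyl-2-oxo-2,4,5,8,9,11a-hexahydrocyclodeca[b]furan-9-yl propanoate, via macrocyclic alcohol 24 (not isolated)
Conditions: HF·pyridine, pyridine, THF, 0 °C; then Ac2O, DMAP (cat.), 0 °C → rt
Reagents that add atoms: acetic anhydride, CC(=O)OC(C)=O
Why: fluoride cleaves the primary silyl ether without acid or base strong enough to harm the cyclic 1,5-diene or the lactone, and the freed primary allylic alcohol is acetylated in the same flask (desilylation–acylation), giving the target.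

**Compound list**
1 | but-2-yn-1-ol | CC#CCO | starting material
2 | sodium cyclic alkenylalanate (2,2-bis(2-methoxyethoxy)-3-methyl-1-oxa-2-aluminacyclopent-3-ene ate complex) | CC1=CCO[Al-]1(OCCOC)OCCOC.[Na+] | intermediate (not isolated)
3 | (Z)-3-bromobut-2-en-1-ol | OC/C=C(/C)Br | intermediate
4 | (Z)-1,3-dibromobut-2-ene | BrC/C=C(/C)Br | intermediate
5 | 3-methylfuran | Cc1ccoc1 | starting material
6 | 2-bromo-3-methylfuran | Cc1ccoc1Br | intermediate
7 | 2-lithio-3-methylfuran | Cc1ccoc1[Li] | intermediate (not isolated)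
8 | 2-[(2Z)-3-bromobut-2-en-1-yl]-3-methylfuran | Cc1ccoc1C/C=C(/C)Br | intermediate
9 | (2Z,6Z)-7-bromo-3-methyl-4-oxoocta-2,6-dienal | O=C/C=C(/C)C(=O)C/C=C(/C)Br | intermediate (not isolated)
10 | (2E,6Z)-7-bromo-3-methyl-4-oxoocta-2,6-dienal | O=C/C=C(\C)C(=O)C/C=C(/C)Br | intermediate
11 | tert-butyldimethyl(prop-2-yn-1-yloxy)silane (commercial silyl ether of propargyl alcohol) | C#CCO[Si](C)(C)C(C)(C)C | starting material
12 | methyl{3-[(tert-butyldimethylsilyl)oxy]prop-1-yn-1-yl}zinc | C[Zn]C#CCO[Si](C)(C)C(C)(C)C | intermediate (not isolated)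
13 | (4R,5E,9Z)-10-bromo-1-[(tert-butyldimethylsilyl)oxy]-4-hydroxy-6-methylundeca-5,9-dien-2-yn-7-one | CC(C)(C)[Si](C)(C)OCC#C[C@H](O)/C=C(\C)C(=O)C/C=C(/C)Br | intermediate
14 | (4R,5E,7S,9Z)-10-bromo-1-[(tert-butyldimethylsilyl)oxy]-6-methylundeca-5,9-dien-2-yne-4,7-diol | CC(C)(C)[Si](C)(C)OCC#C[C@H](O)/C=C(\C)[C@@H](O)C/C=C(/C)Br | intermediate
15 | vinylmagnesium bromide | C=C[Mg]Br | starting material
16 | alkenylmagnesium bromide from anti-addition to 14 (vinyl on C3, MgBr on C2 cis to the C4 alkoxide; both hydroxyls as bromomagnesium alkoxides) | CC(C)(C)[Si](C)(C)OC/C([Mg]Br)=C(\C=C)[C@H](O[Mg]Br)/C=C(\C)[C@@H](O[Mg]Br)C/C=C(/C)Br | intermediate (not isolated)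
17 | (2Z,4R,5E,7S,9Z)-10-bromo-2-{[(tert-butyldimethylsilyl)oxy]methyl}-3-ethenyl-4,7-dihydroxy-6-methylundeca-2,5,9-trienoic acid | CC(C)(C)[Si](C)(C)OC/C(C(=O)O)=C(\C=C)[C@H](O)/C=C(\C)[C@@H](O)C/C=C(/C)Br | intermediate (not isolated)
18 | (5R)-5-[(1E,3S,5Z)-6-bromo-3-hydroxy-2-methylhepta-1,5-dien-1-yl]-3-{[(tert-butyldimethylsilyl)oxy]methyl}-4-ethenylfuran-2(5H)-one | CC(C)(C)[Si](C)(C)OCC1=C(C=C)[C@@H](/C=C(\C)[C@@H](O)C/C=C(/C)Br)OC1=O | intermediate
19 | (1E,3S,5Z)-6-bromo-1-[(2R)-4-{[(tert-butyldimethylsilyl)oxy]methyl}-3-ethenyl-5-oxo-2,5-dihydrofuran-2-yl]-2-methylhepta-1,5-dien-3-yl propanoate | CC(C)(C)[Si](C)(C)OCC1=C(C=C)[C@@H](/C=C(\C)[C@@H](OC(=O)CC)C/C=C(/C)Br)OC1=O | intermediate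
20 | (1E,3S,5Z)-1-[(2R)-3-[2-(9-borabicyclo[3.3.1]nonan-9-yl)ethyl]-4-{[(tert-butyldimethylsilyl)oxy]methyl}-5-oxo-2,5-dihydrofuran-2-yl]-6-bromo-2-methylhepta-1,5-dien-3-yl propanoate | CC(C)(C)[Si](C)(C)OCC1=C(CCB2C3CCCC2CCC3)[C@@H](/C=C(\C)[C@@H](OC(=O)CC)C/C=C(/C)Br)OC1=O | intermediate (not isolated)
21 | (1E,3S,5Z)-6-bromo-1-[(2R)-4-{[(tert-butyldimethylsilyl)oxy]methyl}-3-(2-hydroxyethyl)-5-oxo-2,5-dihydrofuran-2-yl]-2-methylhepta-1,5-dien-3-yl propanoate | CC(C)(C)[Si](C)(C)OCC1=C(CCO)[C@@H](/C=C(\C)[C@@H](OC(=O)CC)C/C=C(/C)Br)OC1=O | intermediate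
22 | (1E,3S,5Z)-6-bromo-1-[(2R)-3-(2-bromoethyl)-4-{[(tert-butyldimethylsilyl)oxy]methyl}-5-oxo-2,5-dihydrofuran-2-yl]-2-methylhepta-1,5-dien-3-yl propanoate | CC(C)(C)[Si](C)(C)OCC1=C(CCBr)[C@@H](/C=C(\C)[C@@H](OC(=O)CC)C/C=C(/C)Br)OC1=O | intermediate
23 | (6Z,9S,10E,11aR)-3-{[(tert-butyldimethylsilyl)oxy]methyl}-6,10-dimethyl-2-oxo-2,4,5,8,9,11a-hexahydrocyclodeca[b]furan-9-yl propanoate | CCC(=O)O[C@H]1C/C=C(/C)CCC2=C(CO[Si](C)(C)C(C)(C)C)C(=O)O[C@@H]2/C=C/1C | intermediate
24 | (6Z,9S,10E,11aR)-3-(hydroxymethyl)-6,10-dimethyl-2-oxo-2,4,5,8,9,11a-hexahydrocyclodeca[b]furan-9-yl propanoate | CCC(=O)O[C@H]1C/C=C(/C)CCC2=C(CO)C(=O)O[C@@H]2/C=C/1C | intermediate (not isolated)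
25 | (6Z,9S,10E,11aR)-3-[(acetyloxy)methyl]-6,10-dimethyl-2-oxo-2,4,5,8,9,11a-hexahydrocyclodeca[b]furan-9-yl propanoate (CNP0238103.1) | CCC(=O)O[C@H]1C/C=C(/C)CCC2=C(COC(C)=O)C(=O)O[C@@H]2/C=C/1C | target

**Count**
Total steps: 13. Longest linear sequence: 12 (steps 1, 2 and 4–13, from but-2-yn-1-ol).

**Steps most likely to fail, with fallbacks**

Step 12 (ring closure) is the most likely to fail. The primary radical can add 5-exo to the side-chain alkene, low-valent nickel can insert into the allylic C–O bonds of the propionate and the lactone, and a ten-membered ring invites oligomers. The product must also stay below about 40 °C to avoid Cope rearrangement of the cyclic 1,5-diene. Fallback: set out from 19, hydroborate with 9-BBN as in step 10 to reach 20, and, instead of oxidising, add this solution slowly to Pd(dppf)Cl2, AsPh3 and Cs2CO3 in DMF/THF/H2O at 40 °C. This B-alkyl Suzuki–Miyaura macrocyclisation closes the same C5–C6 bond by transmetalation and returns to the route at 23. It makes no compound outside the list (F0).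

Step 8 (butenolide formation) is second. The alkenylmagnesium intermediate carries a β-silyloxy group and may eliminate to an allene, the substrate carries two alkoxides and an alkenyl bromide, and the chelated C–Mg bond may carboxylate slowly. Fallback: set out from 10 and run the ProPhenol/Me2Zn alkynylation with methyl propiolate to give methyl (4R,5E,9Z)-10-bromo-4-hydroxy-6-methyl-7-oxoundeca-5,9-dien-2-ynoate F1. Reduce with (R)-Me-CBS and catecholborane to methyl (4R,5E,7S,9Z)-10-bromo-4,7-dihydroxy-6-methylundeca-5,9-dien-2-ynoate F2. Deprotonate both hydroxyls with MeLi, add (CH2=CH)2CuLi at −78 °C (syn-carbocupration, vinyl to the β-carbon), trap the α-cuprio ester with gaseous formaldehyde and acidify. The ester then sits cis to C4 and lactonises to (5R)-5-[(1E,3S,5Z)-6-bromo-3-hydroxy-2-methylhepta-1,5-dien-1-yl]-4-ethenyl-3-(hydroxymethyl)furan-2(5H)-one F3. Selective silylation of the primary hydroxyl (TBSCl, imidazole, 0 °C) returns to the route at 18.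

Step 6 (alkynylation) is third. The 4-oxo-enal 10 is a very electrophilic, base-sensitive ene-dicarbonyl that can undergo conjugate addition or enolise toward C5, and a propargylic ether is not the best alkyne for this catalyst, so the ee may be low. Fallback: set out from 10 and add the lithium acetylide of 11 (n-BuLi, THF, −78 °C; only the aldehyde reacts) to give (5E,9Z)-10-bromo-1-[(tert-butyldimethylsilyl)oxy]-4-hydroxy-6-methylundeca-5,9-dien-2-yn-7-one, racemic at C4, F4. Oxidise with Dess–Martin periodinane to (5E,9Z)-10-bromo-1-[(tert-butyldimethylsilyl)oxy]-6-methylundeca-5,9-dien-2-yne-4,7-dione F5. Reduce both carbonyls with (R)-Me-CBS and catecholborane; the alkenyl flank is the large group at each ketone, so the same catalyst gives 4R and 7S. This returns to the route at 14.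

**Further compounds**
F0 | step 12 | none | none
F1 | step 8 | methyl (4R,5E,9Z)-10-bromo-4-hydroxy-6-methyl-7-oxoundeca-5,9-dien-2-ynoate | COC(=O)C#C[C@H](O)/C=C(\C)C(=O)C/C=C(/C)Br
F2 | step 8 | methyl (4R,5E,7S,9Z)-10-bromo-4,7-dihydroxy-6-methylundeca-5,9-dien-2-ynoate | COC(=O)C#C[C@H](O)/C=C(\C)[C@@H](O)C/C=C(/C)Br
F3 | step 8 | (5R)-5-[(1E,3S,5Z)-6-bromo-3-hydroxy-2-methylhepta-1,5-dien-1-yl]-4-ethenyl-3-(hydroxymethyl)furan-2(5H)-one | OCC1=C(C=C)[C@@H](/C=C(\C)[C@@H](O)C/C=C(/C)Br)OC1=O
F4 | step 6 | (5E,9Z)-10-bromo-1-[(tert-butyldimethylsilyl)oxy]-4-hydroxy-6-methylundeca-5,9-dien-2-yn-7-one (racemic at C4) | CC(C)(C)[Si](C)(C)OCC#CC(O)/C=C(\C)C(=O)C/C=C(/C)Br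
F5 | step 6 | (5E,9Z)-10-bromo-1-[(tert-butyldimethylsilyl)oxy]-6-methylundeca-5,9-dien-2-yne-4,7-dione | CC(C)(C)[Si](C)(C)OCC#CC(=O)/C=C(\C)C(=O)C/C=C(/C)Br
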